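Ring A is cut across three C–C bonds into a 3-alkylcyclobutenone and methoxyethyne. The feature exploited is the 1,3,5-pattern of ring A: the chain on C1, the methoxy on C3 and the hydroxyl on C5 are mutually meta. One thermal pericyclic cascade builds this ring, with the C5 hydroxyl coming from the ketone oxygen and the C3 methoxy from the ynol ether, so the phenol and the methyl ether never have to be told apart. The precursor cyclobutenone carries at its C3 the complete (E)-tetradec-8-enyl chain ending in ring B as its bis(tert-butyldimethylsilyl) ether. It is assembled by Negishi coupling, Julia–Kocienski olefination and Grignard addition to 3-ethoxycyclobutenone.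

Key step: step 9

Assumption: methoxyethyne boils near room temperature and is not a routine catalogue item, so it is made fresh and handled as a cold toluene solution; the six compounds marked starting material are purchased.

Step 1
Reactants: 1 5-bromobenzene-1,3-diol
Product: 2 1-bromo-3,5-bis(tert-butyldimethylsilyloxy)benzene
Conditions: TBSCl (2.4 equiv), imidazole (5 equiv), DMF, 0 °C → rt
Reagents that add atoms: tert-butyldimethylsilyl chloride, CC(C)(C)[Si](C)(C)Cl
Why: Imidazole-mediated O-silylation of both phenols should be clean, and the aryl silyl ethers tolerate organozinc, hydride, amide base, Grignard and neutral thermolysis conditions yet fall together to fluoride at the end.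

Step 2
Reactants: 2 1-bromo-3,5-bis(tert-butyldimethylsilyloxy)benzene; 3 ethyl 6-bromohexanoate
Product: 5 ethyl 6-[3,5-bis(tert-butyldimethylsilyloxy)phenyl]hexanoate, via alkylzinc bromide 4 (not isolated)
Conditions: 3, Zn dust, LiCl, THF, 50 °C; then 2, Pd(OAc)2 (2 mol %), SPhos (4 mol %), THF, rt → 50 °C
Reagents that add atoms: none
Why: Zinc insertion into the primary C–Br bond gives an ester-tolerant alkylzinc reagent, and its Negishi sp2–sp3 coupling with the aryl bromide runs under neutral conditions that leave ester and silyl ethers alone.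

Step 3
Reactants: 5 ethyl 6-[3,5-bis(tert-butyldimethylsilyloxy)phenyl]hexanoate
Product: 7 6-[3,5-bis(tert-butyldimethylsilyloxy)phenyl]hexanal, via aluminium hemiacetal 6 (not isolated)
Conditions: i-Bu2AlH (1.1 equiv), CH2Cl2, −78 °C; MeOH, then aq. potassium sodium tartrate
Reagents that add atoms: none
Why: Partial ester reduction with one equivalent of hydride at −78 °C should stop at the tetrahedral aluminium hemiacetal, which releases the aldehyde only on work-up.

Step 4
Reactants: 8 8-bromooctan-1-ol; 9 1-phenyl-1H-tetrazole-5-thiol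
Product: 10 5-[(8-bromooctyl)sulfanyl]-1-phenyl-1H-tetrazole
Conditions: PPh3, DIAD, THF, 0 °C → rt
Reagents that add atoms: none
Why: Mitsunobu thioetherification alkylates the acidic tetrazolethiol at the activated primary alcohol, which at 0 °C should be faster than displacement of the primary bromide.

Step 5
Reactants: 10 5-[(8-bromooctyl)sulfanyl]-1-phenyl-1H-tetrazole
Product: 11 5-[(8-bromooctyl)sulfonyl]-1-phenyl-1H-tetrazole
Conditions: (NH4)6Mo7O24·4H2O (10 mol %), 30% aq. H2O2, EtOH, 0 °C → rt
Reagents that add atoms: hydrogen peroxide, OO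
Why: Molybdate-catalysed peroxide oxidation takes the sulfide through the sulfoxide to the sulfone and does not touch the alkyl bromide.

Step 6
Reactants: 11 5-[(8-bromooctyl)sulfonyl]-1-phenyl-1H-tetrazole; 7 6-[3,5-bis(tert-butyldimethylsilyloxy)phenyl]hexanal
Product: 13 1-[(E)-14-bromotetradec-6-enyl]-3,5-bis(tert-butyldimethylsilyloxy)benzene, via potassium sulfonyl carbanion 12 (not isolated)
Conditions: KN(SiMe3)2 (1.1 equiv), DME, −60 °C; then 7, −60 °C → rt; aq. NH4Cl
Reagents that add atoms: none
Why: In this Julia–Kocienski olefination the metalated sulfone adds to the aldehyde with kinetic anti selectivity, and stereospecific Smiles rearrangement with anti loss of SO2 and the tetrazololate should set the E alkene, the only stereochemical element of the target, while the primary bromide is not alkylated at this temperature.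

Step 7
Reactants: 13 1-[(E)-14-bromotetradec-6-enyl]-3,5-bis(tert-butyldimethylsilyloxy)benzene; 14 3-ethoxycyclobut-2-en-1-one
Product: 17 3-[(E)-14-[3,5-bis(tert-butyldimethylsilyloxy)phenyl]tetradec-8-enyl]cyclobut-2-en-1-one, via Grignard reagent 15 (not isolated), via magnesium alkoxide 16 (not isolated)
Conditions: Mg (I2 initiation), THF, rt → 40 °C; then 14, THF, −78 → 0 °C; then 1 M aq. HCl, 0 °C
Reagents that add atoms: water, O
Why: This is a Stork–Danheiser alkylative carbonyl transposition, in which the primary Grignard reagent adds 1,2 to the vinylogous ester and dilute acid hydrolyses the enol ether and eliminates water to the 3-alkylcyclobutenone, conditions that the aryl silyl ethers and the remote E alkene should survive.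

Step 8
Reactants: 18 2-chloro-1,1-dimethoxyethane
Product: 20 methoxyethyne, via sodium methoxyethynide 19 (not isolated)
Conditions: NaNH2 (3 equiv), liq. NH3, −33 °C; cold sat. aq. NaCl, −70 °C; distil into toluene at −78 °C
Reagents that add atoms: none
Why: Amide-induced double β-elimination (methanol, then hydrogen chloride) is the classical alkoxyacetylene synthesis; the ynol ether is held as its sodium acetylide and set free by the cold aqueous quench.

Step 9
Reactants: 17 3-[(E)-14-[3,5-bis(tert-butyldimethylsilyloxy)phenyl]tetradec-8-enyl]cyclobut-2-en-1-one; 20 methoxyethyne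
Product: 25 3-[(E)-14-[3,5-bis(tert-butyldimethylsilyloxy)phenyl]tetradec-8-enyl]-5-methoxyphenol, via vinylketene 21 (not isolated), via 4-vinylcyclobutenone 22 (not isolated), via dienylketene 23 (not isolated), via cyclohexadienone 24 (not isolated)
Conditions: 20 (4 equiv), toluene, sealed tube, 80 °C, then 110 °C
Reagents that add atoms: none
Why: Heat opens cyclobutenone 17 by four-electron conrotatory ring opening to vinylketene 21, whose C=C=O unit adds [2+2] across the electron-rich triple bond of 20 to give 4-vinylcyclobutenone 22; a second four-electron opening gives dienylketene 23. Ring A is then closed by six-electron disrotatory electrocyclization of 23, which joins the ketene carbon to the terminal methylene carbon and gives cyclohexadienone 24, and tautomerization gives phenol 25. The closest known reaction type is the Danheiser benzannulation of 3-substituted cyclobutenones with alkoxyalkynes to resorcinol monoethers. No stereocentre is formed, since the sp3 ring carbon of 22 is lost again on ring opening, and the remote E alkene is not involved. The selectivity required is the regiochemistry of the [2+2] step, secured by the polarization of the ynol ether: its unsubstituted, nucleophilic carbon bonds to the electrophilic central ketene carbon, so the methoxy group ends meta to the new hydroxyl and the chain meta to both. The neutral conditions spare the silyl ethers, and the excess of 20 should intercept 21 before it can acylate the phenol of 25.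

Step 10
Reactants: 25 3-[(E)-14-[3,5-bis(tert-butyldimethylsilyloxy)phenyl]tetradec-8-enyl]-5-methoxyphenol
Product: 26 5-[(E)-14-(3-hydroxy-5-methoxyphenyl)tetradec-6-enyl]benzene-1,3-diol
Conditions: Bu4NF (3 equiv), AcOH (3 equiv), THF, 0 °C → rt
Reagents that add atoms: none
Why: Fluoride-induced desilylation cleaves both aryl silyl ethers, and the acetic acid buffer keeps the electron-rich phenols protonated while the methyl ether and the E alkene stay untouched.

Compound list
1 | 5-bromobenzene-1,3-diol | Oc1cc(O)cc(Br)c1 | starting material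
2 | 1-bromo-3,5-bis(tert-butyldimethylsilyloxy)benzene | CC(C)(C)[Si](C)(C)Oc1cc(Br)cc(O[Si](C)(C)C(C)(C)C)c1 | intermediate
3 | ethyl 6-bromohexanoate | CCOC(=O)CCCCCBr | starting material
4 | (6-ethoxy-6-oxohexyl)zinc bromide (formed in the flask) | CCOC(=O)CCCCC[Zn]Br | intermediate
5 | ethyl 6-[3,5-bis(tert-butyldimethylsilyloxy)phenyl]hexanoate | CCOC(=O)CCCCCc1cc(O[Si](C)(C)C(C)(C)C)cc(O[Si](C)(C)C(C)(C)C)c1 | intermediate
6 | diisobutylaluminium ethyl hemiacetal of aldehyde 7 (racemic, formed in the flask) | CCOC(CCCCCc1cc(O[Si](C)(C)C(C)(C)C)cc(O[Si](C)(C)C(C)(C)C)c1)O[Al](CC(C)C)CC(C)C | intermediate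
7 | 6-[3,5-bis(tert-butyldimethylsilyloxy)phenyl]hexanal | O=CCCCCCc1cc(O[Si](C)(C)C(C)(C)C)cc(O[Si](C)(C)C(C)(C)C)c1 | intermediate
8 | 8-bromooctan-1-ol | OCCCCCCCCBr | starting material
9 | 1-phenyl-1H-tetrazole-5-thiol | Sc1nnnn1-c1ccccc1 | starting material
10 | 5-[(8-bromooctyl)sulfanyl]-1-phenyl-1H-tetrazole | BrCCCCCCCCSc1nnnn1-c1ccccc1 | intermediate
11 | 5-[(8-bromooctyl)sulfonyl]-1-phenyl-1H-tetrazole | BrCCCCCCCCS(=O)(=O)c1nnnn1-c1ccccc1 | intermediate
12 | potassium salt of the α-sulfonyl carbanion of 11 (formed in the flask) | [K+].BrCCCCCCC[CH-]S(=O)(=O)c1nnnn1-c1ccccc1 | intermediate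
13 | 1-[(E)-14-bromotetradec-6-enyl]-3,5-bis(tert-butyldimethylsilyloxy)benzene | BrCCCCCCC/C=C/CCCCCc1cc(O[Si](C)(C)C(C)(C)C)cc(O[Si](C)(C)C(C)(C)C)c1 | intermediate
14 | 3-ethoxycyclobut-2-en-1-one | CCOC1=CC(=O)C1 | starting material
15 | bromo[(E)-14-[3,5-bis(tert-butyldimethylsilyloxy)phenyl]tetradec-8-enyl]magnesium (formed in the flask) | Br[Mg]CCCCCCC/C=C/CCCCCc1cc(O[Si](C)(C)C(C)(C)C)cc(O[Si](C)(C)C(C)(C)C)c1 | intermediate
16 | bromomagnesium alkoxide of 1-[(E)-14-[3,5-bis(tert-butyldimethylsilyloxy)phenyl]tetradec-8-enyl]-3-ethoxycyclobut-2-en-1-ol (racemic, formed in the flask) | CCOC1=CC(O[Mg]Br)(CCCCCCC/C=C/CCCCCc2cc(O[Si](C)(C)C(C)(C)C)cc(O[Si](C)(C)C(C)(C)C)c2)C1 | intermediate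
17 | 3-[(E)-14-[3,5-bis(tert-butyldimethylsilyloxy)phenyl]tetradec-8-enyl]cyclobut-2-en-1-one | O=C1C=C(CCCCCCC/C=C/CCCCCc2cc(O[Si](C)(C)C(C)(C)C)cc(O[Si](C)(C)C(C)(C)C)c2)C1 | intermediate
18 | 2-chloro-1,1-dimethoxyethane (chloroacetaldehyde dimethyl acetal) | COC(CCl)OC | starting material
19 | sodium methoxyethynide (formed in the flask) | COC#[C-].[Na+] | intermediate
20 | methoxyethyne | COC#C | intermediate
21 | 3-[(E)-14-[3,5-bis(tert-butyldimethylsilyloxy)phenyl]tetradec-8-enyl]buta-1,3-dien-1-one (vinylketene, formed in the flask) | O=C=CC(=C)CCCCCCC/C=C/CCCCCc1cc(O[Si](C)(C)C(C)(C)C)cc(O[Si](C)(C)C(C)(C)C)c1 | intermediate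
22 | 4-[(10E)-16-[3,5-bis(tert-butyldimethylsilyloxy)phenyl]hexadeca-1,10-dien-2-yl]-3-methoxycyclobut-2-en-1-one (racemic, formed in the flask) | COC1=CC(=O)C1C(=C)CCCCCCC/C=C/CCCCCc2cc(O[Si](C)(C)C(C)(C)C)cc(O[Si](C)(C)C(C)(C)C)c2 | intermediate
23 | (3E)-5-[(E)-14-[3,5-bis(tert-butyldimethylsilyloxy)phenyl]tetradec-8-enyl]-3-methoxyhexa-1,3,5-trien-1-one (dienylketene in the geometry that can cyclize, formed in the flask) | O=C=C/C(OC)=C\C(=C)CCCCCCC/C=C/CCCCCc1cc(O[Si](C)(C)C(C)(C)C)cc(O[Si](C)(C)C(C)(C)C)c1 | intermediate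
24 | 5-[(E)-14-[3,5-bis(tert-butyldimethylsilyloxy)phenyl]tetradec-8-enyl]-3-methoxycyclohexa-2,4-dien-1-one (formed in the flask) | COC1=CC(=O)CC(CCCCCCC/C=C/CCCCCc2cc(O[Si](C)(C)C(C)(C)C)cc(O[Si](C)(C)C(C)(C)C)c2)=C1 | intermediate
25 | 3-[(E)-14-[3,5-bis(tert-butyldimethylsilyloxy)phenyl]tetradec-8-enyl]-5-methoxyphenol | COc1cc(O)cc(CCCCCCC/C=C/CCCCCc2cc(O[Si](C)(C)C(C)(C)C)cc(O[Si](C)(C)C(C)(C)C)c2)c1 | intermediate
26 | 5-[(E)-14-(3-hydroxy-5-methoxyphenyl)tetradec-6-enyl]benzene-1,3-diol | COc1cc(O)cc(CCCCCCC/C=C/CCCCCc2cc(O)cc(O)c2)c1 | target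

Total steps: 10. Longest linear sequence: 7 steps (steps 1, 2, 3, 6, 7, 9, 10, from 1 to 26).

Steps most likely to fail

1. Step 9. The volatile ynol ether may oligomerize or escape before it captures the vinylketene, and the freshly formed phenol may be acylated by vinylketene that has not yet been trapped. Fallback (sets out from 13, returns at 26): ring A is bought instead of built. 3-Bromo-5-methoxyphenol is silylated (TBSCl, imidazole, DMF) to (3-bromo-5-methoxyphenoxy)(tert-butyl)dimethylsilane F1. Bromide 13 is converted with Zn dust and LiCl in THF at 50 °C into bromo[(E)-14-[3,5-bis(tert-butyldimethylsilyloxy)phenyl]tetradec-8-enyl]zinc F2. Negishi coupling of F2 with F1 (Pd(OAc)2, SPhos, THF) should give 1-[(E)-14-[3-(tert-butyldimethylsilyloxy)-5-methoxyphenyl]tetradec-6-enyl]-3,5-bis(tert-butyldimethylsilyloxy)benzene F3. The Bu4NF/AcOH conditions of step 10 then free all three phenols and give 26.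

2. Step 7. Magnesium insertion may be accompanied by Wurtz-type homocoupling, and the basic Grignard reagent may deprotonate the ring CH2 of 14 in place of adding to its carbonyl group. Fallback (sets out from 13, returns at 17): the organometallic and the way it is made are changed. Finkelstein exchange (NaI, acetone, reflux) gives 1-[(E)-14-iodotetradec-6-enyl]-3,5-bis(tert-butyldimethylsilyloxy)benzene F4. Lithium–iodine exchange with t-BuLi (2.1 equiv, pentane/Et2O, −78 °C), which involves no metal surface and hence no homocoupling, gives [(E)-14-[3,5-bis(tert-butyldimethylsilyloxy)phenyl]tetradec-8-enyl]lithium F5. This more nucleophilic reagent should add to 14 at −78 °C, and the same dilute-acid work-up gives 17.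

3. Step 6. E selectivity may erode in the addition and Smiles sequence of two unbranched partners, and carbanion 12 may be alkylated by the primary bromide of a second molecule. Fallback (sets out from 7, returns at 17): the alkene geometry is taken from an alkyne by syn hydrometalation.
- Aldehyde 7 is homologated with lithiated Me3SiCHN2 (Colvin rearrangement, THF, −78 °C → rt) to 1,3-bis(tert-butyldimethylsilyloxy)-5-(hept-6-ynyl)benzene F6.
- Hydrozirconation with Cp2Zr(H)Cl (THF, rt) and iodinolysis (I2, 0 °C) give 1,3-bis(tert-butyldimethylsilyloxy)-5-[(E)-7-iodohept-6-enyl]benzene F7 as a single geometric isomer.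
- Zinc inserts only into the C–Br bond of 1-bromo-7-chloroheptane (Zn dust, LiCl, THF) to give (7-chloroheptyl)zinc bromide F8. Its Negishi coupling with F7 (Pd(PPh3)4, zerovalent palladium, THF, rt) proceeds with retention to 1-[(E)-14-chlorotetradec-6-enyl]-3,5-bis(tert-butyldimethylsilyloxy)benzene F9.
- Mg in refluxing THF converts F9 into chloro[(E)-14-[3,5-bis(tert-butyldimethylsilyloxy)phenyl]tetradec-8-enyl]magnesium F10, which takes the place of 15 in step 7 and gives 17.

Further compounds
F1 | step 9 | (3-bromo-5-methoxyphenoxy)(tert-butyl)dimethylsilane | COc1cc(Br)cc(O[Si](C)(C)C(C)(C)C)c1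
F2 | step 9 | bromo[(E)-14-[3,5-bis(tert-butyldimethylsilyloxy)phenyl]tetradec-8-enyl]zinc | Br[Zn]CCCCCCC/C=C/CCCCCc1cc(O[Si](C)(C)C(C)(C)C)cc(O[Si](C)(C)C(C)(C)C)c1
F3 | step 9 | 1-[(E)-14-[3-(tert-butyldimethylsilyloxy)-5-methoxyphenyl]tetradec-6-enyl]-3,5-bis(tert-butyldimethylsilyloxy)benzene | COc1cc(O[Si](C)(C)C(C)(C)C)cc(CCCCCCC/C=C/CCCCCc2cc(O[Si](C)(C)C(C)(C)C)cc(O[Si](C)(C)C(C)(C)C)c2)c1
F4 | step 7 | 1-[(E)-14-iodotetradec-6-enyl]-3,5-bis(tert-butyldimethylsilyloxy)benzene | ICCCCCCC/C=C/CCCCCc1cc(O[Si](C)(C)C(C)(C)C)cc(O[Si](C)(C)C(C)(C)C)c1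
F5 | step 7 | [(E)-14-[3,5-bis(tert-butyldimethylsilyloxy)phenyl]tetradec-8-enyl]lithium | [Li]CCCCCCC/C=C/CCCCCc1cc(O[Si](C)(C)C(C)(C)C)cc(O[Si](C)(C)C(C)(C)C)c1
F6 | step 6 | 1,3-bis(tert-butyldimethylsilyloxy)-5-(hept-6-ynyl)benzene | C#CCCCCCc1cc(O[Si](C)(C)C(C)(C)C)cc(O[Si](C)(C)C(C)(C)C)c1
F7 | step 6 | 1,3-bis(tert-butyldimethylsilyloxy)-5-[(E)-7-iodohept-6-enyl]benzene | I/C=C/CCCCCc1cc(O[Si](C)(C)C(C)(C)C)cc(O[Si](C)(C)C(C)(C)C)c1
F8 | step 6 | (7-chloroheptyl)zinc bromide | ClCCCCCCC[Zn]Br
F9 | step 6 | 1-[(E)-14-chlorotetradec-6-enyl]-3,5-bis(tert-butyldimethylsilyloxy)benzene | ClCCCCCCC/C=C/CCCCCc1cc(O[Si](C)(C)C(C)(C)C)cc(O[Si](C)(C)C(C)(C)C)c1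
F10 | step 6 | chloro[(E)-14-[3,5-bis(tert-butyldimethylsilyloxy)phenyl]tetradec-8-enyl]magnesium | Cl[Mg]CCCCCCC/C=C/CCCCCc1cc(O[Si](C)(C)C(C)(C)C)cc(O[Si](C)(C)C(C)(C)C)c1
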